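The ring is numbered C1 (carbinol carbon), C2 (side-chain methine), C3 (CMe2), C4–C6 (CH2). Everything rests on cutting the ring bond C5–C6. C6 is a CH2 next to the tertiary carbinol C1(OH)CH3, so C1–O/C6 is read as a 2-methyloxirane and C5 as an α-sulfonyl carbanion. The precursor is an open-chain epoxy sulfone that already carries the complete tetraene chain. One deprotonation closes the six-membered ring by 6-endo opening of the oxirane at its CH2 and releases the equatorial tertiary alcohol with its configuration untouched. C2 is set by a chirality-transferring Johnson–Claisen rearrangement and C1 by a Felkin–Anh methylene transfer.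

Key step: step 12

Assumption: compounds 1, 2, 5, 9, 16 and 17 are taken as commercial; 17 is the pure (2E,6E) isomer, so the three remote chain olefins are bought and only the olefin nearest the ring is made.

Step 1
Reactants: 1 4-(2-methylprop-1-en-1-yl)morpholine; 2 phenyl vinyl sulfone
Product: 4 2,2-dimethyl-4-(phenylsulfonyl)butanal, via aminocyclobutane adduct 3 (not isolated)
Conditions: MeCN, reflux; then H2O, AcOH (cat.), rt
Reagents that add atoms: water, O
Why: Stork-type enamine alkylation, in which the β,β-disubstituted enamine adds to the vinyl sulfone through a [2+2] aminocyclobutane that opens on hydrolysis to the Michael adduct, creating the quaternary CMe2 carbon and installing the sulfone that later carries the ring-closing carbanion.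

Step 2
Reactants: 4 2,2-dimethyl-4-(phenylsulfonyl)butanal; 5 diethyl (3-oxobutan-2-yl)phosphonate
Product: 7 (3E)-3,5,5-trimethyl-7-(phenylsulfonyl)hept-3-en-2-one, via sodium phosphonate carbanion 6 (not isolated)
Conditions: NaH, THF, 0 °C; then 4, 0 °C → reflux
Reagents that add atoms: none
Why: Horner–Wadsworth–Emmons olefination of the non-enolisable aldehyde with the stabilised α-methyl phosphonate anion should give the trisubstituted enone with the quaternary carbon trans to the acetyl group (E).

Step 3
Reactants: 7 (3E)-3,5,5-trimethyl-7-(phenylsulfonyl)hept-3-en-2-one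
Product: 8 (2R,3E)-3,5,5-trimethyl-7-(phenylsulfonyl)hept-3-en-2-ol
Conditions: (S)-1-methyl-3,3-diphenyltetrahydro-1H,3H-pyrrolo[1,2-c][1,3,2]oxazaborole (0.1 equiv), BH3·SMe2, THF, −20 °C; then MeOH, H2O
Reagents that add atoms: none
Why: Corey–Bakshi–Shibata reduction, in which the (S)-oxazaborolidine–borane complex delivers hydride to the carbonyl face that gives the (R)-carbinol (alkenyl group as the large substituent); this centre is relayed to the ring methine in step 4.

Step 4
Reactants: 8 (2R,3E)-3,5,5-trimethyl-7-(phenylsulfonyl)hept-3-en-2-ol; 9 triethyl orthoacetate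
Product: 11 ethyl (3S,4E)-4-methyl-3-[2-methyl-4-(phenylsulfonyl)butan-2-yl]hex-4-enoate, via mixed ketene acetal 10 (not isolated)
Conditions: EtCO2H (cat.), 140 °C, EtOH distilled off
Reagents that add atoms: none
Why: Johnson–Claisen rearrangement through a chair transition state with the carbinol methyl equatorial, so the C–O stereocentre is transferred suprafacially to the new C–C bond and the (R,E)-alcohol should give the (S)-methine (ring C2 of the target) next to the quaternary carbon.

Step 5
Reactants: 11 ethyl (3S,4E)-4-methyl-3-[2-methyl-4-(phenylsulfonyl)butan-2-yl]hex-4-enoate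
Product: 12 (3S,4E)-4-methyl-3-[2-methyl-4-(phenylsulfonyl)butan-2-yl]hex-4-en-1-ol
Conditions: LiAlH4, THF, 0 °C
Reagents that add atoms: none
Why: Hydride reduction of the ester to the primary alcohol; the sulfone and the trisubstituted olefin are inert to LiAlH4 at 0 °C.

Step 6
Reactants: 12 (3S,4E)-4-methyl-3-[2-methyl-4-(phenylsulfonyl)butan-2-yl]hex-4-en-1-ol
Product: 14 (3S)-3-(2-hydroxyethyl)-4,4-dimethyl-6-(phenylsulfonyl)hexan-2-one, via ozonide 13 (not isolated)
Conditions: O3, CH2Cl2, −78 °C; then Me2S, −78 °C → rt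
Reagents that add atoms: ozone, [O-][O+]=O
Why: Ozonolysis of the only C=C bond with reductive work-up unmasks the methyl ketone (the future carbinol carbon C1) and removes the ethylidene carbon as acetaldehyde, without touching the α-stereocentre under these neutral conditions.

Step 7
Reactants: 14 (3S)-3-(2-hydroxyethyl)-4,4-dimethyl-6-(phenylsulfonyl)hexan-2-one
Product: 15 (3S)-3-(2-iodoethyl)-4,4-dimethyl-6-(phenylsulfonyl)hexan-2-one
Conditions: I2, PPh3, imidazole, CH2Cl2, 0 °C
Reagents that add atoms: iodine, II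
Why: Appel iodination of the primary alcohol (open form of the γ-hydroxy ketone) under near-neutral conditions that spare the enolisable α-methine.

Step 8
Reactants: 16 propyne; 17 (2E,6E)-farnesyl bromide
Product: 20 (6E,10E)-7,11,15-trimethylhexadeca-6,10,14-trien-2-yne, via 1,3-dilithiopropyne 18 (not isolated), via lithium acetylide 19 (not isolated)
Conditions: n-BuLi (2 equiv), TMEDA, THF–hexane, −78 → 0 °C; then 17, −78 → 0 °C; then MeI, DMPU, 0 °C → rt
Reagents that add atoms: iodomethane, CI
Why: 1,3-Dilithiopropyne reacts first at its sp3 carbon in an SN2 alkylation with the allylic bromide (olefin geometry retained) and the remaining lithium acetylide is then methylated, giving the 2-alkyne in one flask.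

Step 9
Reactants: 20 (6E,10E)-7,11,15-trimethylhexadeca-6,10,14-trien-2-yne
Product: 22 (2E,6E,10E)-2-iodo-7,11,15-trimethylhexadeca-2,6,10,14-tetraene, via alkenylzirconocene chloride 21 (not isolated)
Conditions: Cp2Zr(H)Cl (1.5 equiv), THF, rt → 45 °C; then I2, 0 °C
Reagents that add atoms: iodine, II
Why: Hydrozirconation–iodination, in which syn addition of Zr–H and equilibration with excess reagent should place zirconium on the methyl-bearing alkyne carbon and iodinolysis with retention gives the (E)-2-iodo-2-alkene; the trisubstituted olefins do not react with Cp2Zr(H)Cl.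

Step 10
Reactants: 15 (3S)-3-(2-iodoethyl)-4,4-dimethyl-6-(phenylsulfonyl)hexan-2-one; 22 (2E,6E,10E)-2-iodo-7,11,15-trimethylhexadeca-2,6,10,14-tetraene
Product: 24 (3S,6E,10E,14E)-6,11,15,19-tetramethyl-3-[2-methyl-4-(phenylsulfonyl)butan-2-yl]icosa-6,10,14,18-tetraen-2-one, via alkylzinc iodide 23 (not isolated)
Conditions: Zn dust, LiCl, THF, 35 °C; then 22, PdCl2(dppf) (5 mol %), THF, 45 °C (dppf = 1,1'-bis(diphenylphosphino)ferrocene)
Reagents that add atoms: none
Why: Negishi coupling, in which zinc inserts into the primary C–I bond and the alkylzinc iodide (tolerant of the ketone and the sulfone) couples with the alkenyl iodide under palladium catalysis with retention of the E geometry, completing the side chain.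

Step 11
Reactants: 24 (3S,6E,10E,14E)-6,11,15,19-tetramethyl-3-[2-methyl-4-(phenylsulfonyl)butan-2-yl]icosa-6,10,14,18-tetraen-2-one
Product: 25 (2R)-2-methyl-2-[(4S,7E,11E,15E)-3,3,7,12,16,20-hexamethyl-1-(phenylsulfonyl)henicosa-7,11,15,19-tetraen-4-yl]oxirane
Conditions: Me3S+ I−, n-BuLi, THF, −10 °C; then 24, −10 °C → rt
Reagents that add atoms: trimethylsulfonium iodide, C[S+](C)C.[I-]
Why: Corey–Chaykovsky methylene transfer, whose irreversible ylide addition should follow the Felkin–Anh model (quaternary substituent anti to the incoming carbon, attack past the methine hydrogen) and so give the (R)-oxirane, which is the C1 configuration of the target; the ylide is not basic enough to deprotonate the sulfone.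

Step 12
Reactants: 25 (2R)-2-methyl-2-[(4S,7E,11E,15E)-3,3,7,12,16,20-hexamethyl-1-(phenylsulfonyl)henicosa-7,11,15,19-tetraen-4-yl]oxirane
Product: 27 (1S,2S)-1,3,3-trimethyl-5-(phenylsulfonyl)-2-[(3E,7E,11E)-3,8,12,16-tetramethylheptadeca-3,7,11,15-tetraen-1-yl]cyclohexan-1-ol, via lithiated sulfone 26 (not isolated)
Conditions: LDA (1.1 equiv), THF–DMPU, −78 °C → rt; then H2O
Reagents that add atoms: none
Why: LDA removes a proton α to the sulfone, and the carbanion opens the oxirane by SN2 attack at its unsubstituted CH2 carbon, forming the C5–C6 ring bond and a tertiary lithium alkoxide. The closest known reaction type is the cyclisation of epoxy sulfones (and the related epoxynitrile cyclisation). The six-membered ring closes in the 6-endo mode with respect to the oxirane, because the alternative 5-exo attack would have to occur at a fully substituted carbon. The carbinol centre is not a reacting centre and keeps the configuration set in step 11, its C–O bond lying anti to the new ring bond and therefore equatorial; the only new stereocentre, the sulfone-bearing carbon, is uncontrolled and is erased in step 13. The step needs attack at CH2 only and deprotonation at one site only, which the quaternary oxirane carbon and the large acidity gap between the sulfone α-protons and all other C–H bonds secure; the main penalty is the syn-diaxial methyl–methyl contact in the chair transition state.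

Step 13
Reactants: 27 (1S,2S)-1,3,3-trimethyl-5-(phenylsulfonyl)-2-[(3E,7E,11E)-3,8,12,16-tetramethylheptadeca-3,7,11,15-tetraen-1-yl]cyclohexan-1-ol
Product: 28 (1S,2S)-1,3,3-trimethyl-2-[(3E,7E,11E)-3,8,12,16-tetramethylheptadeca-3,7,11,15-tetraen-1-yl]cyclohexan-1-ol
Conditions: Na(Hg) (6 % Na), Na2HPO4, MeOH–THF, −20 °C → rt
Reagents that add atoms: none
Why: Reductive desulfonylation, in which electron transfer from sodium amalgam cleaves the C–S bond and the carbanion is protonated by methanol, leaving the isolated trisubstituted olefins and the tertiary alcohol untouched.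

Compound list
1 | 4-(2-methylprop-1-en-1-yl)morpholine | CC(C)=CN1CCOCC1 | starting material
2 | phenyl vinyl sulfone | C=CS(=O)(=O)c1ccccc1 | starting material
3 | 4-[2,2-dimethyl-4-(phenylsulfonyl)cyclobutyl]morpholine (formed in situ, stereoisomer mixture) | CC1(C)CC(S(=O)(=O)c2ccccc2)C1N1CCOCC1 | intermediate
4 | 2,2-dimethyl-4-(phenylsulfonyl)butanal | O=CC(C)(C)CCS(=O)(=O)c1ccccc1 | intermediate
5 | diethyl (3-oxobutan-2-yl)phosphonate | CCOP(=O)(OCC)C(C)C(C)=O | starting material
6 | sodium salt of the carbanion of 5 (formed in situ) | CCOP(=O)(OCC)[C-](C)C(C)=O.[Na+] | intermediate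
7 | (3E)-3,5,5-trimethyl-7-(phenylsulfonyl)hept-3-en-2-one | CC(=O)/C(C)=C/C(C)(C)CCS(=O)(=O)c1ccccc1 | intermediate
8 | (2R,3E)-3,5,5-trimethyl-7-(phenylsulfonyl)hept-3-en-2-ol | C[C@@H](O)/C(C)=C/C(C)(C)CCS(=O)(=O)c1ccccc1 | intermediate
9 | triethyl orthoacetate | CCOC(C)(OCC)OCC | starting material
10 | mixed ketene acetal, 1-ethoxyvinyl ether of 8 (formed in situ) | C=C(OCC)O[C@H](C)/C(C)=C/C(C)(C)CCS(=O)(=O)c1ccccc1 | intermediate
11 | ethyl (3S,4E)-4-methyl-3-[2-methyl-4-(phenylsulfonyl)butan-2-yl]hex-4-enoate | CCOC(=O)C[C@H](/C(C)=C/C)C(C)(C)CCS(=O)(=O)c1ccccc1 | intermediate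
12 | (3S,4E)-4-methyl-3-[2-methyl-4-(phenylsulfonyl)butan-2-yl]hex-4-en-1-ol | OCC[C@H](/C(C)=C/C)C(C)(C)CCS(=O)(=O)c1ccccc1 | intermediate
13 | ozonide (1,2,4-trioxolane) of 12 (formed in situ, ring stereocentres undefined) | CC1OOC(C)([C@@H](CCO)C(C)(C)CCS(=O)(=O)c2ccccc2)O1 | intermediate
14 | (3S)-3-(2-hydroxyethyl)-4,4-dimethyl-6-(phenylsulfonyl)hexan-2-one (in equilibrium with its cyclic hemiketal) | CC(=O)[C@@H](CCO)C(C)(C)CCS(=O)(=O)c1ccccc1 | intermediate
15 | (3S)-3-(2-iodoethyl)-4,4-dimethyl-6-(phenylsulfonyl)hexan-2-one | CC(=O)[C@@H](CCI)C(C)(C)CCS(=O)(=O)c1ccccc1 | intermediate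
16 | propyne | CC#C | starting material
17 | (2E,6E)-farnesyl bromide | CC(C)=CCC/C(C)=C/CC/C(C)=C/CBr | starting material
18 | 1,3-dilithiopropyne (formed in situ) | [Li]CC#C[Li] | intermediate
19 | [(5E,9E)-6,10,14-trimethylpentadeca-5,9,13-trien-1-yn-1-yl]lithium (formed in situ) | CC(C)=CCC/C(C)=C/CC/C(C)=C/CCC#C[Li] | intermediate
20 | (6E,10E)-7,11,15-trimethylhexadeca-6,10,14-trien-2-yne | CC(C)=CCC/C(C)=C/CC/C(C)=C/CCC#CC | intermediate
21 | chlorobis(cyclopentadienyl)[(2E,6E,10E)-7,11,15-trimethylhexadeca-2,6,10,14-tetraen-2-yl]zirconium (formed in situ) | CC(C)=CCC/C(C)=C/CC/C(C)=C/CC/C=C(\C)[Zr](Cl)(C1C=CC=C1)C1C=CC=C1 | intermediate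
22 | (2E,6E,10E)-2-iodo-7,11,15-trimethylhexadeca-2,6,10,14-tetraene | CC(C)=CCC/C(C)=C/CC/C(C)=C/CC/C=C(\C)I | intermediate
23 | [(3S)-3-acetyl-4,4-dimethyl-6-(phenylsulfonyl)hexyl]zinc iodide (formed in situ) | CC(=O)[C@@H](CC[Zn]I)C(C)(C)CCS(=O)(=O)c1ccccc1 | intermediate
24 | (3S,6E,10E,14E)-6,11,15,19-tetramethyl-3-[2-methyl-4-(phenylsulfonyl)butan-2-yl]icosa-6,10,14,18-tetraen-2-one | CC(=O)[C@@H](CC/C(C)=C/CC/C=C(\C)CC/C=C(\C)CCC=C(C)C)C(C)(C)CCS(=O)(=O)c1ccccc1 | intermediate
25 | (2R)-2-methyl-2-[(4S,7E,11E,15E)-3,3,7,12,16,20-hexamethyl-1-(phenylsulfonyl)henicosa-7,11,15,19-tetraen-4-yl]oxirane | C[C@]1(CO1)[C@@H](CC/C(C)=C/CC/C=C(\C)CC/C=C(\C)CCC=C(C)C)C(C)(C)CCS(=O)(=O)c1ccccc1 | intermediate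
26 | α-lithio sulfone of 25 (formed in situ) | C[C@]1(CO1)[C@@H](CC/C(C)=C/CC/C=C(\C)CC/C=C(\C)CCC=C(C)C)C(C)(C)CC([Li])S(=O)(=O)c1ccccc1 | intermediate
27 | (1S,2S)-1,3,3-trimethyl-5-(phenylsulfonyl)-2-[(3E,7E,11E)-3,8,12,16-tetramethylheptadeca-3,7,11,15-tetraen-1-yl]cyclohexan-1-ol (both C5 epimers) | CC(C)=CCC/C(C)=C/CC/C(C)=C/CC/C=C(\C)CC[C@H]1C(C)(C)CC(S(=O)(=O)c2ccccc2)C[C@]1(C)O | intermediate
28 | (1S,2S)-1,3,3-trimethyl-2-[(3E,7E,11E)-3,8,12,16-tetramethylheptadeca-3,7,11,15-tetraen-1-yl]cyclohexan-1-ol | CC(C)=CCC/C(C)=C/CC/C(C)=C/CC/C=C(\C)CC[C@H]1C(C)(C)CCC[C@]1(C)O | target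

Total step count: 13. Longest linear sequence: 11 steps (steps 1–7 and 10–13); the side-chain iodide 22 takes 2 steps (8 and 9).

Steps most likely to fail

Step 12. The ring closure may be slow because of the syn-diaxial methyl–methyl compression in the chair transition state, so that base-induced isomerisation of the oxirane to an allylic alkoxide or intermolecular opening could compete. The fallback sets out from ketone 24 and comes back at target 28, forming the same ring bond by olefin metathesis. CeCl3-promoted addition of vinylmagnesium bromide (same Felkin–Anh sense as step 11) should give the vinyl carbinol F1. Double deprotonation with n-BuLi and C-alkylation with Bu3SnCH2I should give the β-stannyl sulfone F2, and Bu4NF should trigger β-elimination to the terminal olefin F3 (Julia-type methylenation). Ring-closing metathesis with the first-generation Grubbs catalyst RuCl2(PCy3)2(=CHPh), which does not engage the trisubstituted chain olefins, should give the cyclohexenol F4. Diimide (TsNHNH2, NaOAc) or H2 with RhCl(PPh3)3 should then saturate only the cis-disubstituted ring olefin and give 28.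

Step 11. Facial selectivity of the methylene transfer may be poor, and the basic ylide may enolise the ketone and epimerise the α-methine. The fallback sets out from ketone 24 and comes back at epoxide 25, bringing in the CH2 as a non-basic, bulkier hydroxymethyl anion equivalent. Addition of (isopropoxydimethylsilyl)methylmagnesium chloride with CeCl3 should give the silylmethyl carbinol F5. Tamao–Fleming oxidation (H2O2, KF, KHCO3) should give the 1,2-diol F6. One-flask closure with 1-(p-toluenesulfonyl)imidazole and NaH (primary sulfonate, then displacement by the tertiary alkoxide with retention at the carbinol) should give 25.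

Step 9. Regiocontrol of the hydrozirconation may be incomplete, which would carry a constitutional isomer of iodide 22 into the coupling. The fallback sets out from farnesyl bromide 17 and comes back at ketone 24, fixing the positions of methyl and chain by construction. Alkylation of lithiated acetaldehyde N-cyclohexylimine with 17 and hydrolysis should give aldehyde F7. CBr4 and PPh3 should give the 1,1-dibromoalkene F8. Palladium-catalysed trans-selective monoalkylation with alkylzinc iodide 23 (PdCl2(DPEphos)) should give the (Z)-bromoalkene F9. Methylation with Me2Zn and Pd(P(t-Bu)3)2 with retention should give 24.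

Further compounds
F1 | step 12 | vinyl carbinol, (3S,4S,7E,11E,15E)-3,7,12,16,20-pentamethyl-4-[2-methyl-4-(phenylsulfonyl)butan-2-yl]henicosa-1,7,11,15,19-pentaen-3-ol | C=C[C@](C)(O)[C@@H](CC/C(C)=C/CC/C=C(\C)CC/C=C(\C)CCC=C(C)C)C(C)(C)CCS(=O)(=O)c1ccccc1
F2 | step 12 | β-stannyl sulfone, F1 carrying a tributylstannylmethyl group on the sulfonyl-bearing carbon (epimer mixture there) | C=C[C@](C)(O)[C@@H](CC/C(C)=C/CC/C=C(\C)CC/C=C(\C)CCC=C(C)C)C(C)(C)CC(C[Sn](CCCC)(CCCC)CCCC)S(=O)(=O)c1ccccc1
F3 | step 12 | terminal olefin, (3S,4S,7E,11E,15E)-3,7,12,16,20-pentamethyl-4-(2-methylpent-4-en-2-yl)henicosa-1,7,11,15,19-pentaen-3-ol | C=C[C@](C)(O)[C@@H](CC/C(C)=C/CC/C=C(\C)CC/C=C(\C)CCC=C(C)C)C(C)(C)CC=C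
F4 | step 12 | cyclohexenol, (1S,6S)-1,5,5-trimethyl-6-[(3E,7E,11E)-3,8,12,16-tetramethylheptadeca-3,7,11,15-tetraen-1-yl]cyclohex-2-en-1-ol | CC(C)=CCC/C(C)=C/CC/C(C)=C/CC/C=C(\C)CC[C@H]1C(C)(C)CC=C[C@]1(C)O
F5 | step 11 | silylmethyl carbinol, tertiary alcohol from addition of the (isopropoxydimethylsilyl)methyl group to the carbonyl carbon of 24 | CC(C)O[Si](C)(C)C[C@](C)(O)[C@@H](CC/C(C)=C/CC/C=C(\C)CC/C=C(\C)CCC=C(C)C)C(C)(C)CCS(=O)(=O)c1ccccc1
F6 | step 11 | 1,2-diol, (2R,3S,6E,10E,14E)-2,6,11,15,19-pentamethyl-3-[2-methyl-4-(phenylsulfonyl)butan-2-yl]icosa-6,10,14,18-tetraene-1,2-diol | OC[C@](C)(O)[C@@H](CC/C(C)=C/CC/C=C(\C)CC/C=C(\C)CCC=C(C)C)C(C)(C)CCS(=O)(=O)c1ccccc1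
F7 | step 9 | aldehyde, (4E,8E)-5,9,13-trimethyltetradeca-4,8,12-trienal | CC(C)=CCC/C(C)=C/CC/C(C)=C/CCC=O
F8 | step 9 | 1,1-dibromoalkene, (5E,9E)-1,1-dibromo-6,10,14-trimethylpentadeca-1,5,9,13-tetraene | CC(C)=CCC/C(C)=C/CC/C(C)=C/CCC=C(Br)Br
F9 | step 9 | (Z)-bromoalkene, (3S,6Z,10E,14E)-6-bromo-11,15,19-trimethyl-3-[2-methyl-4-(phenylsulfonyl)butan-2-yl]icosa-6,10,14,18-tetraen-2-one | CC(=O)[C@@H](CC/C(Br)=C/CC/C=C(\C)CC/C=C(\C)CCC=C(C)C)C(C)(C)CCS(=O)(=O)c1ccccc1
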